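The numbers are made up; no experiment stands behind them.

Passage between the phases, at 0.16 s⁻¹, runs faster than the first-order losses of the reagent in the reaction phase, at 0.0642 s⁻¹ with the starting material as charged.

    reagent in the reaction phase ⇌ reagent in the second phase, rate k1*([reagent in the reaction phase] - [reagent in the second phase]/K1) per volume of the first phase (K1 = 0.95, k1 = 0.16 s⁻¹)
    starting material + reagent in the reaction phase → target (k2 = 2.2 M⁻¹ s⁻¹)
    reagent in the reaction phase → decomposed reagent (k3 = 0.040 s⁻¹)
    2 reagent in the reaction phase → homo dimer (k4 = 6.4 M⁻¹ s⁻¹)
    reagent in the reaction phase → decomposition product (k5 = 9.7 × 10⁻⁶ s⁻¹)

starting material 0.011 M; reagent in the second phase 0.0275 M; time 50 s; volume of the second phase over the first 2.0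

- where a step has two of a species, its rate is k times that concentration squared, and two are used at each turn
- in the second phase: reagent in the second phase; everything else is in the first
- charges count per volume of the first phase; a concentration in a rate is the amount of a species over the volume of its own phase; every rate counts per litre of the first phase
- run time (flask): 50 s

1. the target standing at 50 s, as a percentage of the starting material charged
2. the change that raises the amount of target at 50 s, in percent of the starting material charged most ("none" if none brings more than 2 percentage points) (Friday's / Tuesday's / none)
3. amount of target at 50 s, in percent of the starting material charged, after Tuesday's

We count the reagent as one pool over both phases and climb the ladder of times. Passage by itself relaxes the phases toward partition with a time of 4.09 s, and at partition 34.5% of the pool stands in the reaction phase. Dimerisation comes next: with the phases at partition it would at first halve the pool in 23.9 s. Decomposition and capture by the starting material, taken as pseudo-first-order, give the pool a life of 45.2 s, longer than the dimer time, which is itself longer than the passage time. Because passage is quick, we take it as instant.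

The pool is charged once and drains, so the quantity we carry is the exposure N, the rate constant of capture times the time integral of the reagent in the reaction phase, so that e^(−N) of the starting material remains. Integrating the pool gives N = g·ln(1 + r(1 − e^(−t/τ))), with τ the pool life, r the pool life over the dimer time, here 1.89, and g the capture constant over the dimer constant, scaled by the pool, here 0.498. At 50 s this gives 0.408, so we commit to 33.5%. With passage taken as instant, Tuesday's does not enter N, so our figure after it stays the same, while Friday's doubles r and gives 46.6%, so we choose Friday's.

The forecast says 30.5% (27% to 34%), Friday's, and 34.5% (31% to 38%) after Tuesday's, since “the feed is soon near partition equilibrium”.

The simulation gives 32.7%, and 33.8% after Tuesday's; Friday's is best, worth 16 percentage points against 1.1 points. Read back, this flask's target is an exposure of 0.396, beside our 0.408. At 10.6 s this flask's decomposition used reagent at 0.60 of the rate of dimerisation. For the neighbour charged with 60.0% of this flask's starting material, the exposure reckoned the same way gives 34.8% of its own charge, and the simulated neighbour holds 33.7%.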